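Remark on the chemistry: labdane numbering (C1–C20) is used for every bicyclic compound. The descriptors of the target correspond to (2R,5R,9R,10R,13S), an ent-labdane: trans-fused decalin, C20 axial, H5 and H9 on the face opposite C20, C9 chain and C2 acetate equatorial. Where the sense of a chiral catalyst, ligand or auxiliary matters, the antipode is defined by a stated model reaction.

## The problem

Compound 25 is the diacetate of an ent-labd-7-ene-2,15-diol. Ring A of its trans-decalin carries the gem-dimethyl carbon C4, an equatorial acetoxy group at C2 and the axial methyl C20 on quaternary C10; ring B carries the C7=C8 alkene with its methyl C17 and, at C9, a six-carbon chain ending in a primary acetate. The ring stereocentres depend on one another: C5 and C10 fix the trans fusion, and the C2 oxygen is equatorial, so it can be reached through an enolisable carbonyl precursor. The C9 chain is also equatorial but lies on the C20 face, from which an external reagent will not approach, so C9 has to be set by intramolecular transfer from a neighbouring centre. C13 is too far from the ring to be controlled by it and needs reagent control; its epimer would be very hard to separate. The C7=C8 alkene can migrate to C8=C9 under acid and will not survive hydrogenation, C1, C3 and C6 are bare methylenes, and the two acetates cannot pass through hydride or Grignard chemistry. The enabling feature is in ring A: C4 is fully substituted and sits on C5, while C10 carries the unit C1–C2 with oxygen on C2, so C2 and C3 can be the alkene carbons of a vinyl ketone that is captured first by a tertiary C4 radical and then, as its enolate, by a C1 aldehyde on C10.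

## Retrosynthesis

**Acetates last.** Both C–O acetyl bonds of 25 are cut to give diol 24. The chain is built with a Grignard reagent and finished with a hydride, so no acetate placed earlier would survive. The forward step is a plain double acylation.

**C12–C13.** Diol 24 comes from ester 22, which is cut between C12 and C13 into bromide 19 (as Grignard reagent 21) and methyl crotonate 20. This cut creates C13 in the bond-forming step under catalyst control and uses a four-carbon commodity for C13–C16. The neighbouring cut at C11–C12 would need an electrophilic C11 next to the hindered ring. Bringing C13 in as a preformed stereocentre would need a multi-step chiral fragment. The forward reaction must give high catalyst control with the valuable partner as the nucleophile.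

**C9–C11 with transposition of the alkene.** Bromide 19 goes back through 18 and diol 17 to ester 16, and 16 is cut at C9–C11 by an orthoester Claisen transform to allylic alcohol 14. This is preferred to conjugate addition at C9 of a ring B enone, which would come axially, anti to C20, and give the wrong epimer. The [3,3] shift carries the configuration of C7–O across to C9 on the same face and leaves the alkene at C7=C8. The forward reaction needs the C7 hydroxyl on the C20 face (pseudo-equatorial) and a ring B that can reach the boat-like geometry of the shift.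

**C8–C17 and the C7 alcohol.** Alcohol 14 comes from enone 13 by 1,2-reduction, and the C8 methyl of 13 is cut back through iodide 12 to the unsubstituted enone 11. Iodination and cross-coupling place the methyl regiospecifically on the enone α-carbon and avoid enolate regiochemistry.

**C2–O and C1.** Acetate 11 comes from methyl ketone 10 by Baeyer–Villiger oxidation, which turns a C–C bond made in the annulation into the C–O bond of the target with retention. Ketone 10 comes from aldol 8 by removing the C1 hydroxyl through thionocarbonate 9. Deoxygenation is placed before the oxidation so that no 1,2-diol monoester, prone to acyl migration, is formed.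

**Ring A (key disconnection).** In 8 the bonds C3–C4 and C1–C2 are cut, giving cyclohexenone aldehyde 6 and methyl vinyl ketone 7. One operation builds ring A, the quaternary C4, the C2 carbon–oxygen precursor and the trans fusion from a monocyclic compound with two stereocentres. A polar Robinson-type annulation could not make the quaternary C4–C3 bond. The forward reaction asks for chemoselective hydrogen-atom transfer to the isopropenyl group and aldol capture of the enolate.

**Ring B.** Enone 6 is cut at C9–C10 and C5–C6 into dienal 3 and aminosiloxydiene 4 (cycloadduct 5 is hydrolysed in the flask). The E geometry of 3 becomes the trans relation of formyl and isopropenyl. Dienal 3 is cut at its C2=C3 bond into methacrolein 1 and formyl ylide 2.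

## Roads not taken

**Alternative 1:** Ring B would be closed last, cutting C9–C10 and C7–C8, by an intramolecular Diels–Alder reaction. The dienophile is a butynoate ester hanging from the C2 oxygen of a ring A vinylcyclohexene, A2. Heating A2 would let the diene C10=C5–C6=C7 add the alkyne and give the bridged lactone A1, with ring B as a 1,4-diene.

- Merits: the single stereocentre of A2 (C2) is relayed to quaternary C10 through the tether, and C17 and C11 arrive in the cycloaddition. Here it is better than the chosen plan, which spends steps 7 to 10 on those two carbons.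
- Weak points: ester tethers prefer the extended conformation, the diene terminus C10 is fully substituted, and the alkyne is only ester-activated, so forcing conditions are expected.
- Neither C5 nor C9 is a stereocentre in A1. C5 needs a face- and site-selective reduction of C5=C6 beside C8=C9. While the lactone is closed it holds C11 on the face opposite C20, so the lactone must be opened and C9 equilibrated while the alkene is moved to C7=C8 without overshooting.
- Against this the chosen plan sets C5 and C10 together in one cycloaddition and sets C9 by a suprafacial shift.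

**Alternative 2:** Ring A would be made by cutting C1–C10 and C4–C5, an intermolecular Diels–Alder reaction between 2,6-dimethyl-1,4-benzoquinone A4 and the 2-silyloxy diene A5 under a chiral oxazaborolidinium Lewis acid. The product is the cis-fused enedione A3.

- Merits: the cheapest starting materials, a quinone cycloaddition with firm enantioselective precedent, and C10, C4, the C2 oxygen and C17 in place after one step. In cost and in the precedent of its asymmetric step it is better than the chosen plan, whose cycloaddition extends a method beyond its proven dienophiles.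
- Weak points: the reacting terminus of A5 carries a cis methyl group, which disfavours the s-cis conformer and makes the two new quaternary carbons (C4, C10) hard to form. A3 is cis-fused and must be epimerised at C5.
- A3 has carbonyl groups at C6 and C9 that the target lacks. C6 has to be deoxygenated, and the hindered C9 carbonyl has to become CH–CH2R with the right configuration while C7=C8 stays.
- The chosen plan has oxygen only at C7 in ring B, where the Claisen step needs it.

**Alternative 3:** Ring B would be closed by cutting C8–C9. A cationic phosphine–gold catalyst activates the alkyne of the alkynyl silyl enol ether A7 and the enol ether carbon C9 attacks C8 (6-endo-dig), giving aldehyde A6.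

- Merits: ring B arrives in its final oxidation state with C7=C8, C17 and C11 as an aldehyde, and C9 is equatorial and α to the aldehyde. This is better than the chosen plan, which needs four steps for the same ground.
- Weak points: A7 already holds the vicinal C5/C10 pair with the quaternary carbon, so the hard stereochemical problem is moved into the precursor. Attack at C7 (5-exo-dig) competes with the 6-endo mode for an internal alkyne.
- A6 has no oxygen at C2, so a later hydration of C1=C2 must choose C2, the right face and the right alkene.
- The chosen plan makes the C5/C10 pair from two simple components and installs the C2 oxygen in the ring-forming step.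

Key step: step 3

## Steps

Step 1
Reactants: 1 methacrolein; 2 2-(triphenylphosphoranylidene)propanal
Product: 3 (2E)-2,4-dimethylpenta-2,4-dienal
Conditions: 1 (excess), BHT (trace), PhMe, 80 °C, sealed vessel
Reagents that add atoms: none
Why: Wittig olefination with a stabilised α-methyl formyl ylide, which gives the E-trisubstituted enal; excess 1 suppresses a second homologation of the product.

Step 2
Reactants: 3 (2E)-2,4-dimethylpenta-2,4-dienal; 4 (E)-3-(tert-butyldimethylsilyloxy)-N,N-dimethylbuta-1,3-dien-1-amine
Product: 6 (1S,6R)-1-methyl-4-oxo-6-(prop-1-en-2-yl)cyclohex-2-ene-1-carbaldehyde, via amino silyl enol ether cycloadduct 5 (not isolated)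
Conditions: 2,2-dimethyl-α,α,α′,α′-tetra(1-naphthyl)-1,3-dioxolane-4,5-dimethanol (20 mol%), PhMe, −78 → −40 °C; then 1 M HCl, THF, 0 °C
Reagents that add atoms: none
Why: Hydrogen-bond-catalysed enantioselective Diels–Alder reaction of an aminosiloxydiene with an α-branched enal, in which the amino terminus bonds to the formyl-bearing carbon and the suprafacial addition turns the E geometry of 3 into the trans relation of formyl and isopropenyl; acid then hydrolyses the silyl enol ether and eliminates dimethylamine to the enone. The diol antipode is the one that converts methacrolein and 4 into (R)-4-formyl-4-methylcyclohex-2-enone, which presents the same enal face and should set C10 and C5 of 6 as drawn.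

Step 3
Reactants: 6 (1S,6R)-1-methyl-4-oxo-6-(prop-1-en-2-yl)cyclohex-2-ene-1-carbaldehyde; 7 methyl vinyl ketone
Product: 8 (4aS,5S,6R,8aR)-6-acetyl-5-hydroxy-4a,8,8-trimethyl-4a,5,6,7,8,8a-hexahydronaphthalen-2(1H)-one
Conditions: Fe(acac)3 (30 mol%), PhSiH3, 7 (3 equiv), EtOH/(CH2OH)2, 0 °C → rt
Reagents that add atoms: none
Why: Fe(acac)3 and PhSiH3 form an iron hydride that transfers a hydrogen atom to the CH2 terminus of the isopropenyl group, giving the tertiary C4 radical; this adds to the unsubstituted β-carbon of 7 (C3–C4), and the α-keto radical is reduced by divalent iron to an iron enolate that adds to the neighbouring C1 aldehyde (C1–C2). The closest known reaction type is the iron-hydride radical–polar crossover annulation of γ,δ-unsaturated aldehydes with enones to cyclohexanols. Ring A closes in the aldol event by a 6-(enolexo)-exo-trig addition. C5 and C10 are untouched, and because formyl and isopropenyl are trans on ring B the new ring can only be trans-fused with C20 axial. C2 is set in a chair transition state that keeps the acetyl group equatorial, and being enolisable it also reaches that position on equilibration; C1 is expected with the hydroxyl equatorial but is removed in step 5. Hydrogen-atom transfer must choose the electron-rich 1,1-disubstituted alkene over the two electron-poor enone alkenes, which the hydridic character of the iron hydride secures, and the radical must take 7 (unhindered, in excess) rather than the neopentyl C9 of a second molecule of 6. The enolate must attack the aldehyde and not C9 of the ring B enone; the aldehyde is the stronger electrophile and sits gauche to the enolate-bearing arm.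

Step 4
Reactants: 8 (4aS,5S,6R,8aR)-6-acetyl-5-hydroxy-4a,8,8-trimethyl-4a,5,6,7,8,8a-hexahydronaphthalen-2(1H)-one
Product: 9 O-phenyl thionocarbonate of 8 at the C1 oxygen (ring configuration as in 8)
Conditions: PhOC(S)Cl, pyridine, DMAP (cat.), CH2Cl2, 0 °C → rt
Reagents that add atoms: O-phenyl chlorothionoformate, S=C(Cl)Oc1ccccc1
Why: Thioacylation of a secondary alcohol for Barton–McCombie deoxygenation; the equatorial C1–O bond lies near the plane of the C2 enol and is poorly aligned for β-elimination, so the aldol should survive the mild base.

Step 5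
Reactants: 9 O-phenyl thionocarbonate of 8
Product: 10 (4aS,6R,8aR)-6-acetyl-4a,8,8-trimethyl-4a,5,6,7,8,8a-hexahydronaphthalen-2(1H)-one
Conditions: Bu3SnH, AIBN (cat.), PhMe, 90 °C; then DBU (cat.), rt
Reagents that add atoms: none
Why: Barton–McCombie radical deoxygenation gives the C1 methylene; the C10–C1 bond lies near the nodal plane of the C8=C9 π bond, which disfavours cyclisation of the C1 radical onto C9. The DBU stage converges any axial C2 epimer to the equatorial acetyl group.

Step 6
Reactants: 10 (4aS,6R,8aR)-6-acetyl-4a,8,8-trimethyl-4a,5,6,7,8,8a-hexahydronaphthalen-2(1H)-one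
Product: 11 (2R,4aR,8aS)-4,4,8a-trimethyl-6-oxo-1,2,3,4,4a,5,6,8a-octahydronaphthalen-2-yl acetate
Conditions: mCPBA, CH2Cl2, 0 °C → rt
Reagents that add atoms: 3-chloroperoxybenzoic acid, OOC(=O)c1cccc(Cl)c1
Why: Baeyer–Villiger oxidation of a methyl ketone, in which the secondary ring carbon migrates with retention and gives the equatorial C2 acetate; the conjugated, electron-poor enone is much slower to oxidise or epoxidise.

Step 7
Reactants: 11 (2R,4aR,8aS)-4,4,8a-trimethyl-6-oxo-1,2,3,4,4a,5,6,8a-octahydronaphthalen-2-yl acetate
Product: 12 (2R,4aR,8aR)-7-iodo-4,4,8a-trimethyl-6-oxo-1,2,3,4,4a,5,6,8a-octahydronaphthalen-2-yl acetate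
Conditions: I2, pyridine, CH2Cl2, rt
Reagents that add atoms: iodine, II
Why: α-Iodination of a cyclic enone by amine conjugate addition, iodination and elimination, well established for γ,γ-disubstituted cyclohexenones.

Step 8
Reactants: 12 (2R,4aR,8aR)-7-iodo-4,4,8a-trimethyl-6-oxo-1,2,3,4,4a,5,6,8a-octahydronaphthalen-2-yl acetate
Product: 13 (2R,4aR,8aS)-4,4,7,8a-tetramethyl-6-oxo-1,2,3,4,4a,5,6,8a-octahydronaphthalen-2-yl acetate
Conditions: Me4Sn, Pd2(dba)3 (cat.), AsPh3, CuI (cat.), NMP, 80 °C
Reagents that add atoms: tetramethylstannane, C[Sn](C)(C)C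
Why: Stille methylation of an α-iodoenone under neutral conditions (zerovalent palladium) that leave the acetate alone; it places C17 on C8.

Step 9
Reactants: 13 (2R,4aR,8aS)-4,4,7,8a-tetramethyl-6-oxo-1,2,3,4,4a,5,6,8a-octahydronaphthalen-2-yl acetate
Product: 14 (2R,4aR,6R,8aS)-6-hydroxy-4,4,7,8a-tetramethyl-1,2,3,4,4a,5,6,8a-octahydronaphthalen-2-yl acetate
Conditions: NaBH4, CeCl3·7H2O, MeOH, −78 → 0 °C
Reagents that add atoms: none
Why: Luche 1,2-reduction; hydride enters C7 along the axial trajectory, as in rigid cyclohexenones, and gives the pseudo-equatorial alcohol on the C20 face, while the acetate is untouched at low temperature.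

Step 10
Reactants: 14 (2R,4aR,6R,8aS)-6-hydroxy-4,4,7,8a-tetramethyl-1,2,3,4,4a,5,6,8a-octahydronaphthalen-2-yl acetate
Product: 16 ethyl 2-[(1R,4aR,7R,8aR)-7-acetoxy-2,5,5,8a-tetramethyl-1,4,4a,5,6,7,8,8a-octahydronaphthalen-1-yl]acetate, via mixed ketene acetal 15 (not isolated)
Conditions: MeC(OEt)3 (excess), EtCO2H (cat.), xylene, 140 °C, EtOH distilled off
Reagents that add atoms: triethyl orthoacetate, CCOC(C)(OCC)OCC
Why: Johnson–Claisen rearrangement: orthoester exchange and loss of ethanol give the allyl ketene acetal, whose suprafacial [3,3] shift forms C9–C11 on the face that carried the C7 oxygen (the C20 face) and moves the alkene to C7=C8. The shift is known for pseudo-equatorial allylic alcohols held in rigid polycycles and there delivers carbon next to an angular methyl group on its own face.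

Step 11
Reactants: 16 ethyl 2-[(1R,4aR,7R,8aR)-7-acetoxy-2,5,5,8a-tetramethyl-1,4,4a,5,6,7,8,8a-octahydronaphthalen-1-yl]acetate
Product: 17 (2R,4aR,8R,8aR)-8-(2-hydroxyethyl)-4,4,7,8a-tetramethyl-1,2,3,4,4a,5,8,8a-octahydronaphthalen-2-ol
Conditions: LiAlH4, THF, 0 °C → rt; aqueous work-up
Reagents that add atoms: none
Why: Hydride reduction of the ethyl ester to the C12 alcohol with cleavage of the C2 acetate, which could not pass the Grignard step.

Step 12
Reactants: 17 (2R,4aR,8R,8aR)-8-(2-hydroxyethyl)-4,4,7,8a-tetramethyl-1,2,3,4,4a,5,8,8a-octahydronaphthalen-2-ol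
Product: 18 (2R,4aR,8R,8aR)-8-(2-bromoethyl)-4,4,7,8a-tetramethyl-1,2,3,4,4a,5,8,8a-octahydronaphthalen-2-ol
Conditions: CBr4, PPh3, CH2Cl2, 0 °C
Reagents that add atoms: carbon tetrabromide, BrC(Br)(Br)Br
Why: Appel bromination, which takes the unhindered primary alcohol much faster than the secondary ring alcohol.

Step 13
Reactants: 18 (2R,4aR,8R,8aR)-8-(2-bromoethyl)-4,4,7,8a-tetramethyl-1,2,3,4,4a,5,8,8a-octahydronaphthalen-2-ol
Product: 19 [(2R,4aR,8R,8aR)-8-(2-bromoethyl)-4,4,7,8a-tetramethyl-1,2,3,4,4a,5,8,8a-octahydronaphthalen-2-yl]oxy(triethyl)silane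
Conditions: TESOTf, 2,6-lutidine, CH2Cl2, −78 °C
Reagents that add atoms: triethylsilyl trifluoromethanesulfonate, CC[Si](CC)(CC)OS(=O)(=O)C(F)(F)F
Why: Silylation of the secondary alcohol with a silyl triflate and a hindered base, fast at low temperature and without displacement of the bromide; the triethylsilyl ether is stable to Grignard reagents and is removed by dilute acid.

Step 14
Reactants: 19 [(2R,4aR,8R,8aR)-8-(2-bromoethyl)-4,4,7,8a-tetramethyl-1,2,3,4,4a,5,8,8a-octahydronaphthalen-2-yl]oxy(triethyl)silane; 20 methyl (E)-but-2-enoate (methyl crotonate)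
Product: 22 methyl (3S)-3-methyl-5-[(1R,4aR,7R,8aR)-2,5,5,8a-tetramethyl-7-(triethylsilyloxy)-1,4,4a,5,6,7,8,8a-octahydronaphthalen-1-yl]pentanoate, via Grignard reagent 21 (not isolated)
Conditions: Mg, Et2O, reflux; then added slowly to CuBr·SMe2 (5 mol%), 1-[2-(diphenylphosphino)ferrocenyl]ethyldicyclohexylphosphine (Josiphos, 6 mol%), 20 (excess), t-BuOMe, −75 °C; aqueous work-up
Reagents that add atoms: none
Why: Copper-catalysed enantioselective conjugate addition of a primary alkyl Grignard reagent to an α,β-unsaturated ester (monovalent copper with a ferrocenyl diphosphine), a reaction established for 20 with linear Grignard reagents; it forms C12–C13 and sets C13 under catalyst control. The ligand antipode is the one that converts EtMgBr and 20 into (S)-methyl 3-methylpentanoate, which corresponds to 13S here.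

Step 15
Reactants: 22 methyl (3S)-3-methyl-5-[(1R,4aR,7R,8aR)-2,5,5,8a-tetramethyl-7-(triethylsilyloxy)-1,4,4a,5,6,7,8,8a-octahydronaphthalen-1-yl]pentanoate
Product: 24 (2R,4aR,8R,8aR)-8-[(3S)-5-hydroxy-3-methylpentyl]-4,4,7,8a-tetramethyl-1,2,3,4,4a,5,8,8a-octahydronaphthalen-2-ol, via triethylsilyl ether alcohol 23 (not isolated)
Conditions: LiAlH4, THF, 0 °C; then 1 M HCl, MeOH, rt
Reagents that add atoms: none
Why: Hydride reduction of the methyl ester to the C15 alcohol, followed in the same flask by acid hydrolysis of the triethylsilyl ether; brief dilute acid at room temperature should not move the C7=C8 alkene.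

Step 16
Reactants: 24 (2R,4aR,8R,8aR)-8-[(3S)-5-hydroxy-3-methylpentyl]-4,4,7,8a-tetramethyl-1,2,3,4,4a,5,8,8a-octahydronaphthalen-2-ol
Product: 25 (2R,4aR,8R,8aR)-8-[(3S)-5-acetoxy-3-methylpentyl]-4,4,7,8a-tetramethyl-1,2,3,4,4a,5,8,8a-octahydronaphthalen-2-yl acetate
Conditions: Ac2O, pyridine, DMAP (cat.), CH2Cl2, rt
Reagents that add atoms: acetic anhydride, CC(=O)OC(C)=O
Why: DMAP-catalysed acylation of the primary and the equatorial secondary alcohol; no stereocentre is touched.

## Compound list

1 | methacrolein (2-methylprop-2-enal) | CC(=C)C=O | starting material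
2 | 2-(triphenylphosphoranylidene)propanal | CC(C=O)=P(c1ccccc1)(c1ccccc1)c1ccccc1 | starting material
3 | (2E)-2,4-dimethylpenta-2,4-dienal | O=C/C(C)=C/C(C)=C | intermediate
4 | (E)-3-(tert-butyldimethylsilyloxy)-N,N-dimethylbuta-1,3-dien-1-amine | CN(C)/C=C/C(=C)O[Si](C)(C)C(C)(C)C | starting material
5 | amino silyl enol ether cycloadduct, formed in the flask (formyl trans to isopropenyl; drawn as the endo-formyl adduct with the amino group cis to formyl; the configuration at the amino carbon is lost in the next stage) | O=C[C@@]1(C)[C@@H](N(C)C)C=C(O[Si](C)(C)C(C)(C)C)C[C@@H]1C(C)=C | intermediate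
6 | (1S,6R)-1-methyl-4-oxo-6-(prop-1-en-2-yl)cyclohex-2-ene-1-carbaldehyde | O=C[C@@]1(C)C=CC(=O)C[C@@H]1C(C)=C | intermediate
7 | methyl vinyl ketone (but-3-en-2-one) | CC(=O)C=C | starting material
8 | (4aS,5S,6R,8aR)-6-acetyl-5-hydroxy-4a,8,8-trimethyl-4a,5,6,7,8,8a-hexahydronaphthalen-2(1H)-one | O[C@H]1[C@H](C(C)=O)CC(C)(C)[C@H]2CC(=O)C=C[C@]12C | intermediate
9 | O-phenyl thionocarbonate of 8 at the C1 oxygen | S=C(Oc1ccccc1)O[C@H]1[C@H](C(C)=O)CC(C)(C)[C@H]2CC(=O)C=C[C@]12C | intermediate
10 | (4aS,6R,8aR)-6-acetyl-4a,8,8-trimethyl-4a,5,6,7,8,8a-hexahydronaphthalen-2(1H)-one | C1[C@H](C(C)=O)CC(C)(C)[C@H]2CC(=O)C=C[C@]12C | intermediate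
11 | (2R,4aR,8aS)-4,4,8a-trimethyl-6-oxo-1,2,3,4,4a,5,6,8a-octahydronaphthalen-2-yl acetate | C1[C@H](OC(C)=O)CC(C)(C)[C@H]2CC(=O)C=C[C@]12C | intermediate
12 | (2R,4aR,8aR)-7-iodo-4,4,8a-trimethyl-6-oxo-1,2,3,4,4a,5,6,8a-octahydronaphthalen-2-yl acetate | C1[C@H](OC(C)=O)CC(C)(C)[C@H]2CC(=O)C(I)=C[C@]12C | intermediate
13 | (2R,4aR,8aS)-4,4,7,8a-tetramethyl-6-oxo-1,2,3,4,4a,5,6,8a-octahydronaphthalen-2-yl acetate | C1[C@H](OC(C)=O)CC(C)(C)[C@H]2CC(=O)C(C)=C[C@]12C | intermediate
14 | (2R,4aR,6R,8aS)-6-hydroxy-4,4,7,8a-tetramethyl-1,2,3,4,4a,5,6,8a-octahydronaphthalen-2-yl acetate (C7 hydroxyl on the C20 face) | C1[C@H](OC(C)=O)CC(C)(C)[C@H]2C[C@@H](O)C(C)=C[C@]12C | intermediate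
15 | mixed ketene acetal (1-ethoxyvinyl ether of 14 at the C7 oxygen), formed in the flask | C1[C@H](OC(C)=O)CC(C)(C)[C@H]2C[C@@H](OC(=C)OCC)C(C)=C[C@]12C | intermediate
16 | ethyl 2-[(1R,4aR,7R,8aR)-7-acetoxy-2,5,5,8a-tetramethyl-1,4,4a,5,6,7,8,8a-octahydronaphthalen-1-yl]acetate | CCOC(=O)C[C@@H]1C(C)=CC[C@@H]2C(C)(C)C[C@@H](OC(C)=O)C[C@@]12C | intermediate
17 | (2R,4aR,8R,8aR)-8-(2-hydroxyethyl)-4,4,7,8a-tetramethyl-1,2,3,4,4a,5,8,8a-octahydronaphthalen-2-ol | OCC[C@@H]1C(C)=CC[C@@H]2C(C)(C)C[C@@H](O)C[C@@]12C | intermediate
18 | (2R,4aR,8R,8aR)-8-(2-bromoethyl)-4,4,7,8a-tetramethyl-1,2,3,4,4a,5,8,8a-octahydronaphthalen-2-ol | BrCC[C@@H]1C(C)=CC[C@@H]2C(C)(C)C[C@@H](O)C[C@@]12C | intermediate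
19 | [(2R,4aR,8R,8aR)-8-(2-bromoethyl)-4,4,7,8a-tetramethyl-1,2,3,4,4a,5,8,8a-octahydronaphthalen-2-yl]oxy(triethyl)silane | BrCC[C@@H]1C(C)=CC[C@@H]2C(C)(C)C[C@@H](O[Si](CC)(CC)CC)C[C@@]12C | intermediate
20 | methyl (E)-but-2-enoate (methyl crotonate) | C/C=C/C(=O)OC | starting material
21 | Grignard reagent from 19 (C12–MgBr), formed in the flask | Br[Mg]CC[C@@H]1C(C)=CC[C@@H]2C(C)(C)C[C@@H](O[Si](CC)(CC)CC)C[C@@]12C | intermediate
22 | methyl (3S)-3-methyl-5-[(1R,4aR,7R,8aR)-2,5,5,8a-tetramethyl-7-(triethylsilyloxy)-1,4,4a,5,6,7,8,8a-octahydronaphthalen-1-yl]pentanoate | COC(=O)C[C@@H](C)CC[C@@H]1C(C)=CC[C@@H]2C(C)(C)C[C@@H](O[Si](CC)(CC)CC)C[C@@]12C | intermediate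
23 | (3S)-3-methyl-5-[(1R,4aR,7R,8aR)-2,5,5,8a-tetramethyl-7-(triethylsilyloxy)-1,4,4a,5,6,7,8,8a-octahydronaphthalen-1-yl]pentan-1-ol, formed in the flask | OCC[C@@H](C)CC[C@@H]1C(C)=CC[C@@H]2C(C)(C)C[C@@H](O[Si](CC)(CC)CC)C[C@@]12C | intermediate
24 | (2R,4aR,8R,8aR)-8-[(3S)-5-hydroxy-3-methylpentyl]-4,4,7,8a-tetramethyl-1,2,3,4,4a,5,8,8a-octahydronaphthalen-2-ol | OCC[C@@H](C)CC[C@@H]1C(C)=CC[C@@H]2C(C)(C)C[C@@H](O)C[C@@]12C | intermediate
25 | (2R,4aR,8R,8aR)-8-[(3S)-5-acetoxy-3-methylpentyl]-4,4,7,8a-tetramethyl-1,2,3,4,4a,5,8,8a-octahydronaphthalen-2-yl acetate | CC(=O)OCC[C@@H](C)CC[C@@H]1C(C)=CC[C@@H]2C(C)(C)C[C@@H](OC(C)=O)C[C@@]12C | target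

## Step count and least certain steps

Total step count: 16. Longest linear sequence: 16 steps (1 to 25).

**Step 3 (key step).** The cascade is most likely to be interrupted after the radical addition. The iron enolate may be protonated by the alcoholic medium before it reaches the neopentyl aldehyde, or it may add in Michael fashion to C9 of the ring B enone; reduction of the C4 radical to an isopropyl group is a further loss. The fallback sets out from 6 and returns at 8. The reductive olefin–enone coupling of 6 with 7 is run under the same iron hydride conditions and is allowed to stop at the open-chain stage, giving (1S,6R)-1-methyl-6-(2-methyl-5-oxohexan-2-yl)-4-oxocyclohex-2-ene-1-carbaldehyde F1. This keto aldehyde is then closed in a separate polar step, an amine-catalysed 6-(enolexo) aldolisation through the more substituted enamine of the methyl ketone (pyrrolidinium acetate, CH2Cl2, rt). Strong base, which would favour the Michael pathway, is avoided, and the same two bonds and the same ring are formed.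

**Step 2.** The method is established for α-substituted acroleins, and the extra β-substituent of 3 may make the cycloaddition too slow at the temperatures where hydrogen-bond catalysis is selective. Raising the temperature would let the uncatalysed reaction erode the enantioselectivity, and the distal isopropenyl C=C of the dienal could compete as the dienophile. The fallback sets out from 3 and returns at 6 and replaces catalyst control by auxiliary control in a thermal reaction. Dienal 3 is heated in PhMe with the known C2-symmetric diene (2S,5S)-1-[(1E)-3-(tert-butyldimethylsilyloxy)buta-1,3-dien-1-yl]-2,5-diphenylpyrrolidine F2. This is drawn for the (2S,5S) amine; the antipode is fixed by the same methacrolein model reaction as in step 2. The product is the pyrrolidinyl silyl enol ether cycloadduct F3, and the same acid treatment (1 M HCl, THF) gives 6 and returns the amine. The thermal reaction tolerates the hindered dienophile at 40 to 80 °C because its facial bias does not depend on a low-temperature catalyst–substrate complex.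

**Step 10.** The rigid trans-decalin holds the C7–O bond pseudo-equatorial, so the [3,3] shift has to pass through a boat-like ring B. At the temperature and acidity that this demands, the allylic mixed orthoester may instead ionise or eliminate to a diene, with loss of the C7 stereochemical information. The fallback sets out from 14 and returns at 17 and generates the ketene acetal without acid. Heating 14 with N,N-dimethylacetamide dimethyl acetal in PhMe (Eschenmoser–Claisen) gives, through the ketene N,O-acetal F4, the amide 2-[(1R,4aR,7R,8aR)-7-acetoxy-2,5,5,8a-tetramethyl-1,4,4a,5,6,7,8,8a-octahydronaphthalen-1-yl]-N,N-dimethylacetamide F5. The more electron-rich ketene N,O-acetal rearranges at lower temperature under neutral conditions. LiEt3BH in THF then reduces the tertiary amide to the primary alcohol and cleaves the acetate, giving diol 17.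

**Step 14.** Two things may go wrong: incomplete catalyst control at the remote centre C13, whose epimer could not be removed at this stage, and loss of the organomagnesium reagent by Wurtz coupling or protonation on small scale. The fallback sets out from 19 (through 21) and returns at 23; it uses a covalently bound auxiliary, so that the minor C13 isomer becomes a separable diastereomer. Grignard reagent 21 is converted with CuBr·SMe2 (stoichiometric) into the organocopper reagent and added to (4S)-3-[(2E)-but-2-enoyl]-4-phenyl-1,3-oxazolidin-2-one F6 in THF at −40 °C. In the chelated s-cis conformer the phenyl group shields one face, and addition anti to it gives the 13S imide F7 (the conjugate adduct carrying the bicyclic chain with its triethylsilyl ether). After purification, LiBH4 in wet Et2O cleaves the auxiliary reductively and gives alcohol 23, which is hydrolysed to 24 as in step 15.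

## Further compounds

F1 | step 3 | (1S,6R)-1-methyl-6-(2-methyl-5-oxohexan-2-yl)-4-oxocyclohex-2-ene-1-carbaldehyde | O=C[C@@]1(C)C=CC(=O)C[C@@H]1C(C)(C)CCC(C)=O
F2 | step 2 | (2S,5S)-1-[(1E)-3-(tert-butyldimethylsilyloxy)buta-1,3-dien-1-yl]-2,5-diphenylpyrrolidine | C=C(O[Si](C)(C)C(C)(C)C)/C=C/N1[C@H](c2ccccc2)CC[C@H]1c1ccccc1
F3 | step 2 | pyrrolidinyl silyl enol ether cycloadduct of 3 and F2 (formyl trans to isopropenyl, amino group cis to formyl) | O=C[C@@]1(C)[C@@H](N2[C@H](c3ccccc3)CC[C@H]2c2ccccc2)C=C(O[Si](C)(C)C(C)(C)C)C[C@@H]1C(C)=C
F4 | step 10 | ketene N,O-acetal of 14 (1-(dimethylamino)vinyl ether at the C7 oxygen) | C1[C@H](OC(C)=O)CC(C)(C)[C@H]2C[C@@H](OC(=C)N(C)C)C(C)=C[C@]12C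
F5 | step 10 | 2-[(1R,4aR,7R,8aR)-7-acetoxy-2,5,5,8a-tetramethyl-1,4,4a,5,6,7,8,8a-octahydronaphthalen-1-yl]-N,N-dimethylacetamide | CN(C)C(=O)C[C@@H]1C(C)=CC[C@@H]2C(C)(C)C[C@@H](OC(C)=O)C[C@@]12C
F6 | step 14 | (4S)-3-[(2E)-but-2-enoyl]-4-phenyl-1,3-oxazolidin-2-one | C/C=C/C(=O)N1[C@@H](c2ccccc2)COC1=O
F7 | step 14 | (4S)-3-[(3S)-3-methyl-5-(bicyclic triethylsilyloxy chain as in 22)pentanoyl]-4-phenyl-1,3-oxazolidin-2-one | O=C(C[C@@H](C)CC[C@@H]1C(C)=CC[C@@H]2C(C)(C)C[C@@H](O[Si](CC)(CC)CC)C[C@@]12C)N1[C@@H](c2ccccc2)COC1=O
A1 | alternative 1 | bridged tricyclic lactone with ring B as a 1,4-diene | O=C1O[C@@H]2CC(C)(C)C3=CCC(C)=C1[C@]3(C)C2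
A2 | alternative 1 | 3,5,5-trimethyl-4-vinylcyclohex-3-en-1-yl but-2-ynoate (C2 configured as in the target) | CC#CC(=O)O[C@@H]1CC(C)(C)C(C=C)=C(C)C1
A3 | alternative 2 | cis-fused enedione adduct with C2 silyl enol ether | O=C1C(C)=CC(=O)[C@H]2C(C)(C)C=C(O[Si](C(C)C)(C(C)C)C(C)C)C[C@@]12C
A4 | alternative 2 | 2,6-dimethyl-1,4-benzoquinone | CC1=CC(=O)C=C(C)C1=O
A5 | alternative 2 | 4-methyl-2-(triisopropylsilyloxy)penta-1,3-diene | C=C(O[Si](C(C)C)(C(C)C)C(C)C)C=C(C)C
A6 | alternative 3 | trans-fused bicyclic C11 aldehyde with C7=C8 and C1=C2 alkenes | O=C[C@@H]1C(C)=CC[C@@H]2C(C)(C)CC=C[C@@]12C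
A7 | alternative 3 | alkynyl silyl enol ether: ring A cyclohexene with a but-2-ynyl group on C5 and a 2-(tert-butyldimethylsilyloxy)vinyl group on C10 | CC#CC[C@@H]1C(C)(C)CC=C[C@@]1(C)C=CO[Si](C)(C)C(C)(C)C
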